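The easy step comes first: substrate takes up reagent in the reaction phase and becomes target, and target takes up more of it and becomes over-reacted product. Both steps use that same reagent, so dividing one rate by the other removes it. Let s and T be the substrate and target left, as fractions of the charge, and κ the rate constant of the later step over that of the earlier, the selectivity factor. Then dT/d(ln s) = κT − s, which integrates to T = (s^κ − s)/(1 − κ).

| setting | north-east | west | north | flask |
|---|---|---|---|---|
| substrate | 0.0050 M | 0.0075 M | 0.010 M | 0.010 M |
| reagent in the second phase | 1.5 equiv | 1.5 equiv | 2.2 equiv | 1.50 equiv |
| remark | run made earlier | run made earlier | run made earlier |  |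
| time |  |  |  | 1.0 h |
| volume of the second phase over the first |  |  |  | 2.0 |

| run | time / min | target / % | substrate / % |
|---|---|---|---|
| north-east | 10.0 | 53 | 35 |
| north-east | 20.0 | 54 | 15 |
| north-east | 30.0 | 48 | 12 |
| north-east | 40.0 | 50 | 10 |
| north-east | 50.0 | 46 | 4 |
| north-east | 60.0 | 41 | 4 |
| west | 4.00 | 33 | 69 |
| west | 12.0 | 55 | 26 |
| west | 20.0 | 54 | 16 |
| west | 30.0 | 46 | 9 |
| west | 50.0 | 42 | 2 |
| west | 60.0 | 43 | 4 |
| north | 5.00 | 48 | 40 |
| north | 10.0 | 52 | 10 |
| north | 15.0 | 41 | 3 |
| north | 30.0 | 20 | 0 |
| north | 60.0 | 6 | 0 |

(readings scatter by 2 percentage points)

- in the second phase: reagent in the second phase; everything else is in the first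
- charges count per volume of the first phase; a concentration in a rate is the amount of a species over the volume of its own phase; every rate counts per litre of the first phase
- the numbers in the tables scatter with a standard deviation of 2 percentage points
- candidate steps: reagent in the reaction phase + target -> over-reacted product; reagent in the reaction phase <-> reagent in the second phase; substrate + reagent in the reaction phase -> target
- the earlier runs hold the two phases in the same ratio of volumes as the flask asked about

1. target at 1.0 h, in percent of the substrate charged
2. part of the substrate charged that has reacted at 1.0 h

In the north run, from 5.00 min to 10.0 min, 30 percentage points of substrate went but target gained 4 points, so 26 points of target went on. That loss over mean target times the logarithm of the fall in substrate reads κ = 0.375.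

The north-east and west runs, at the flask's equivalents, both read 4 % substrate at 60.0 min. That s gives T = 41.4 %. The reagent used is then 2(1 − s) − T, or 1.51 equivalents, which matches the flask's charge of 1.50 equiv, the limiting reagent. So we expect about 41.4 % target and 96.0 % reacted.

The forecast gives 42 % and 96.5 %, and says “both should then plateau”. The flask gives 42.4 % target and 95.5 % reacted.

    reagent in the reaction phase + target → over-reacted product (k = 29.5 M⁻¹ min⁻¹)
    reagent in the reaction phase ⇌ reagent in the second phase, rate k2*([reagent in the reaction phase] - [reagent in the second phase]/K2) per volume of the first phase (partition coefficient = 0.370, kL = 0.107 min⁻¹)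
    substrate + reagent in the reaction phase → target (k = 77.5 M⁻¹ min⁻¹)

The over-reaction step is the main reason this flask falls short of full target: it holds 42.4 % target at 1.0 h, and without that step >99.9 %. With the flask's 4.52 % substrate at 1.00 h, our κ gives 42.9 % target. The same flask read at 25 min holds 8.62 % substrate, for which κ gives 50.0 %, and it stands at 49.6 % target.

The earlier runs and the new flask were computed from invented constants.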